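The easy step is a sum over the last reading of the epsilon run: at 60.0 s the starting material stands at 85.3%, adduct at 0.2% and target at 0%, so 15 percentage points sit in something unlisted. Adduct and target are the small thing here, with no reading above 0.4%, so I leave them as a correction and reckon the large loss by itself.

all flasks: starting material 20 mM

|  | solid reagent | temperature | remark | time |
|---|---|---|---|---|
| epsilon | 20 mM | 35 °C | run made earlier |  |
| south-east | 10.0 mM | 35 °C |  | 10 min |
| north-west | 10.0 mM | 45 °C |  | 10 min |
| west | 10.0 mM | 55 °C |  | 10 min |

epsilon run (percent of the starting material charged)

| time / s | adduct / % | target / % | starting material / % |
|---|---|---|---|
| 10.0 | 0 | 0 | 97.1 |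
| 12.0 | 0 | 0 | 96.9 |
| 20.0 | 0.1 | 0.4 | 94.8 |
| 30.0 | 0.3 | 0.1 | 92.1 |
| 50.0 | 0.1 | 0 | 87.7 |
| 60.0 | 0.2 | 0 | 85.3 |

(each reading ± 0.3 percentage points)

- the earlier runs were read with a standard deviation of 0.3 percentage points
- at the start none of the solid reagent is in solution
- the earlier runs do not show what temperature does; that part of a forecast is a guess
- a reading or a percentage of target counts all its forms, free or not

1. which of these there is most of at the end, counted by the starting material in it, south-east (target / starting material / adduct)
2. which of these there is most of at the end, counted by the starting material in it, north-west (target / starting material / adduct)
3. which of these there is most of at the end, counted by the starting material in it, west (target / starting material / adduct)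
4. final amount of the leader among these, as a percentage of the starting material charged, in south-east
5. final amount of the leader among these, as a percentage of the starting material charged, in north-west
6. final amount of the leader among these, as a percentage of the starting material charged, in west

The readings do not separate a plain exponential from a second-order loss, and I commit to the second, with molecules of starting material consumed in pairs. Then c(starting material), relative to its charge, follows the reciprocal of 1 + t/τ. The pairing time τ is the time in which c(starting material) falls to half at a charge of 20 mM, and it equals reading time times remaining over lost: 5.80 min.

Now I turn the settings one at a time. The solid reagent goes from 20 mM to 10.0 mM; none of it is in solution at the start, yet the loss already shows at the first reading, so I expect this cut to change little. The time goes to 10 min, which gives 36.7% in south-east. Temperature is a guess: if each step up makes the rate twice as fast, north-west holds 22.5% and west 12.7%. Starting material leads in each.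

The forecast also names starting material as leader, but at 58% in south-east, 52% in north-west and 50% in west, on the ground that “If consumption is 1:1, the starting material cannot fall below about 50%”. My figures are lower, and we part on whether the solid reagent governs the loss.

The flask gives starting material as leader in south-east, starting material in north-west and starting material in west, at 34.1%, 21.7% and 12.9%.

    solid reagent ⇌ partner, rate k1*(cs1 - [partner]) while solid is left; crystals form when [partner] > cs1 (solubility = 2.80 mM, k = 0.250 /min)
    crystals ⇌ target, rate k2*(cs2 - [target]) while solid is left; crystals form when [target] > cs2 (solubility = 13.0 mM, k = 0.910 /min)
    2 starting material → homo dimer (k = 4.30 /M/min, Ea = 52.0 kJ/mol)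
    adduct → target (k = 0.0410 /min, Ea = 97.0 kJ/mol)
    starting material + partner ⇌ adduct (K = 97.0 /M, k = 12.0 /M/min, Ea = 47.0 kJ/mol, ΔH = −35.0 kJ/mol)
    (constants at 35 °C)

Moving the solid reagent from the epsilon charge to that of south-east leaves 85.0% against 85.0% at the last epsilon reading, while moving the time instead gives 34.1%. With the turning of two starting material into homo dimer taken away, south-east ends at 90.3% instead of 34.1%, which is a part of the story. The pairing time leaves a gap of 2.6 points in south-east, the small correction, beside 4.51% adduct and 1.05% target there. The difference in temperature is the main reason that west ends at 12.9% of starting material against 34.1% in south-east.

For north-west stopped at 4.0 min, the pairing time with the same guessed factor gives 42.0% of starting material. The computed flask holds 42.0% of starting material.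

(The numbers in the tables were computed for an exercise, and the scatter is random.)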